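## The problem

The target is a biflavonoid in which C3′ of ring B of an apigenin (flavone) unit is bonded to C8 of a (2R,3R)-dihydrokaempferol (flavanonol) unit. The biaryl bond joins a carbon flanked by two oxygens (C7–O and C8a–O1 of flavanonol ring A) to a carbon ortho to a phenol, so it is hindered. The three oxygens of that phloroglucinol ring must also be told apart: one becomes O1, C8 carries the aryl group, C4a the carbonyl, and C6 stays free. The only stereocentres are the contiguous C2 and C3 of the flavanonol, trans to each other. The trans relation is the thermodynamic one, but the absolute configuration has to come from outside. Flavanonol ring C is the fragile part: base enolises C3, opens the O1–C2 bond and epimerises or oxidises the ring, and C2–O1 is a 4-oxybenzylic ether that a strong acid can ionise. Seven hydroxyl groups need protection, and all late steps must therefore be non-basic and short. What makes the plan possible is that flavanonol C2, C3, C4 and ring B are the carbon skeleton of a 3-aryl-2,3-dioxygenated propanoic acid, that is of an aryl glycidate. In addition, ring A is nucleophilic enough at C4a to be acylated by a carboxylic acid tethered through O1, and that tether can reach C4a but not C6.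

## Retrosynthesis

**Protecting groups, 18 from 17 from 16.** The target 18 is traced back to hexaether 17 (five benzyl ethers, one methyl ether at the flavanonol 4′-oxygen, free 3-OH) and then to its 3-acetate 16. Benzyl is chosen for the five phenols because it is cleaved by BBr3 at low temperature. The methyl ether comes with the purchased epoxide and is the only group that needs the reagent at higher temperature. An all-methyl scheme would save benzylations but would expose ring C to BBr3 for much longer. The acetate is taken off by acid, not base, because of the enolisable C3.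

**C4–C4a, 16 from 14.** Cutting the bond between the ketone carbon and ring A gives the acyclic (2R,3R)-2-acetoxy-3-aryloxy acid 14. The neighbouring cuts (O1–C2 last by opening a chalcone epoxide, or C2–C3 by an aldol) would require the stereocentres to be made by asymmetric catalysis on a large biaryl. This cut instead puts both stereocentres into a three-carbon acid that can be bought as an epoxide, and the tether decides C4a against C6. The forward reaction must acylate a very electron-rich arene without ionising the benzylic C–O bond.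

**O1–C2, 14 from 13 from 12 from 10 and 11.** Acid 14 comes from hydroxy acid 13 and methyl ester 12. Cutting the aryl ether bond of 12 gives biaryl phenol 10 and methyl (2R,3S)-3-(4-methoxyphenyl)glycidate 11. The phenoxide must attack the benzylic carbon of 11 with inversion (S to R) and leave the ester-bearing carbon alone. That carbon then becomes flavanonol C3 with the correct R configuration, and no stereocentre has to be created.

**Biaryl bond, 10 from 9 and 7.** The C8–C3′ bond is cut to iodophenol 9 and flavone boronate 7. Boron is placed on the flavone side because a 2,4,6-trioxygenated arylboron compound loses boron to protonation too easily. The phenol of 9 is left free because it is the nucleophile of the next step. The coupling must tolerate three ortho substituents.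

**Iodide, 9 from 8.** Iodophenol 9 comes from 3,5-bis(benzyloxy)phenol 8 by iodination at one of the two equivalent positions next to the hydroxyl group. The forward step has to avoid the position between the two benzyloxy groups.

**Flavone, 7 from 6 from 5 from 2 and 4.** Boronate 7 comes from iodide 6 by borylation. Flavone 6 comes from 2′-hydroxychalcone 5 by oxidative cyclisation, and 5 from acetophenone 2 and aldehyde 4 by aldol condensation. These come from 2′,4′,6′-trihydroxyacetophenone 1 and 4-hydroxy-3-iodobenzaldehyde 3 by benzylation. The iodine that later becomes the biaryl bond is already in place in 3.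

## Roads not taken

**Alternative 1:** Both O1–C2 bonds are cut at once. The precursor A1 is a biaryl carrying a 2,4,6-tris(methoxymethoxy)phenyl ynone on one arm and a methoxymethyl-protected chalcone epoxide on the other. HCl in methanol and tetrahydrofuran would remove the methoxymethyl groups, and the freed phenols would add to the ynone and open the epoxide at its benzylic carbon. The product A2 is the target as its flavanonol 5,7-dibenzyl ether.
- Merits: two rings close in one operation, the epoxide closure is the classical way to trans-flavanonols, and the synthesis ends with a hydrogenolysis. That last point is better than the chosen plan, which needs BBr3 at the end.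
- Weak points: A1 must hold an ynone and an epoxy ketone together, and a nucleophilic asymmetric epoxidation would attack the ynone first, so the order of assembly is constrained. The stereocentres would come from asymmetric epoxidation of a twisted, doubly ortho-substituted chalcone. One pot must also get two regiochemical choices right (six-ring against five-ring closure at the ynone, benzylic against alpha opening of the epoxide) while HCl and methanol can add to the ynone.
- Comparison: the chosen plan buys the stereocentre pair and closes the two heterocycles separately, so each can be optimised on its own.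

**Alternative 2:** Three C–C bonds of flavanonol ring A are cut (C8–C8a, C6–C7, C4a–C8a). Heating aryl siloxyalkyne A3 with 3-ethoxycyclobutenone A4 would run a Danheiser benzannulation (vinylketene, [2+2] addition, ring opening, 6π closure). The product A5 is a 2-arylphloroglucinol with free C8a-OH, C7-OTIPS and C5-OEt.
- Merits: all three ring A oxygens are differentiated and the aryl group is placed without ambiguity. The chosen plan reaches this only through the site selectivity of a phenol iodination and a hindered cross-coupling, so this road is better on that point.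
- Weak points: the ring that is built is an achiral benzene, available otherwise as a phloroglucinol derivative. A3 needs several steps and is moisture-sensitive. After A5 both pyranone rings, both stereocentres and the conversion of the acetal into the flavone are still to be done, and the C5 ethyl ether again needs a Lewis acid at the end.
- Comparison: the chosen plan accepts a selectivity risk at step 6, for which a directed-metalation fallback is given, in exchange for a much shorter route.

**Alternative 3:** Flavone ring C is cut at C4a–C4, C4–C3 and O1–C2. Iodophenol 9, CO and the ethynyl-bearing flavanonol A6 would react with PdCl2(PPh3)2 in diethylamine (carbonylative Sonogashira coupling, then 6-endo closure). The product A7 is the fully protected target.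
- Merits: the route is convergent, the flavone arm is short, and an all-benzyl and silyl protection would allow a hydrogenolytic finish, again milder than BBr3.
- Weak points: A6 already contains the finished flavanonol, so the stereochemical problem is only moved upstream. That base-sensitive ring must then survive a hot secondary amine, which can enolise C3, open ring C and epimerise it. The electron-rich, doubly ortho-substituted iodophenol is slow in oxidative addition. Five-ring closure to an aurone and coupling without CO to a benzofuran both compete.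
- Comparison: the chosen plan makes the flavone first by robust chemistry and exposes the flavanonol only to acidic reagents in its last three steps.

Key step: step 11

Assumption: the biaryl axis, which carries no descriptor in the target structure, is taken as not needing control, and 3,5-bis(benzyloxy)phenol is taken as a purchasable phloroglucinol derivative.

## Steps

Step 1
Reactants: 1 2′,4′,6′-trihydroxyacetophenone
Product: 2 1-[2,4-bis(benzyloxy)-6-hydroxyphenyl]ethanone
Conditions: BnBr (2.1 equiv), K2CO3, DMF, 0 °C to rt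
Reagents that add atoms: benzyl bromide, BrCc1ccccc1
Why: Williamson etherification; the hydroxyl group hydrogen-bonded to the ketone is the least acidic and least nucleophilic and should stay free.

Step 2
Reactants: 3 4-hydroxy-3-iodobenzaldehyde
Product: 4 4-(benzyloxy)-3-iodobenzaldehyde
Conditions: BnBr, K2CO3, DMF, rt
Reagents that add atoms: benzyl bromide, BrCc1ccccc1
Why: Williamson etherification of an acidic phenol; the aldehyde and the aryl iodide are inert to these conditions.

Step 3
Reactants: 2 1-[2,4-bis(benzyloxy)-6-hydroxyphenyl]ethanone; 4 4-(benzyloxy)-3-iodobenzaldehyde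
Product: 5 (E)-1-[2,4-bis(benzyloxy)-6-hydroxyphenyl]-3-[4-(benzyloxy)-3-iodophenyl]prop-2-en-1-one
Conditions: KOH (aq.), EtOH/THF, rt
Reagents that add atoms: none
Why: Claisen–Schmidt condensation; the aldehyde cannot enolise, and dehydration of the aldol gives the conjugated E-chalcone.

Step 4
Reactants: 5 (E)-1-[2,4-bis(benzyloxy)-6-hydroxyphenyl]-3-[4-(benzyloxy)-3-iodophenyl]prop-2-en-1-one
Product: 6 5,7-bis(benzyloxy)-2-[4-(benzyloxy)-3-iodophenyl]-4H-chromen-4-one
Conditions: I2 (cat.), DMSO, 130 °C
Reagents that add atoms: none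
Why: iodine-catalysed oxidative cyclisation of a 2′-hydroxychalcone (oxa-Michael closure, alpha-iodination, loss of HI, with DMSO turning HI back into I2); benzyl ethers and the aryl iodide should survive.

Step 5
Reactants: 6 5,7-bis(benzyloxy)-2-[4-(benzyloxy)-3-iodophenyl]-4H-chromen-4-one
Product: 7 5,7-bis(benzyloxy)-2-[4-(benzyloxy)-3-(4,4,5,5-tetramethyl-1,3,2-dioxaborolan-2-yl)phenyl]-4H-chromen-4-one
Conditions: B2pin2, PdCl2(dppf) (cat.), KOAc, 1,4-dioxane, 90 °C
Reagents that add atoms: bis(pinacolato)diboron, CC1(C)OB(OC1(C)C)B1OC(C)(C)C(C)(C)O1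
Why: Miyaura borylation of an aryl iodide; the weak acetate base prevents the boronate from coupling with unreacted iodide.

Step 6
Reactants: 8 3,5-bis(benzyloxy)phenol
Product: 9 3,5-bis(benzyloxy)-2-iodophenol
Conditions: NIS (1.0 equiv), CH2Cl2, −78 to 0 °C
Reagents that add atoms: N-iodosuccinimide, O=C1CCC(=O)N1I
Why: electrophilic aromatic iodination; the two equivalent positions next to the hydroxyl group are favoured by number and by lower steric demand over the position between the two benzyloxy groups, and low temperature with one equivalent limits double iodination.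

Step 7
Reactants: 9 3,5-bis(benzyloxy)-2-iodophenol; 7 5,7-bis(benzyloxy)-2-[4-(benzyloxy)-3-(4,4,5,5-tetramethyl-1,3,2-dioxaborolan-2-yl)phenyl]-4H-chromen-4-one
Product: 10 5,7-bis(benzyloxy)-2-{4-(benzyloxy)-3-[2,4-bis(benzyloxy)-6-hydroxyphenyl]phenyl}-4H-chromen-4-one
Conditions: Pd(OAc)2 (cat.), SPhos, K3PO4, toluene/H2O, 90 °C
Reagents that add atoms: none
Why: Suzuki–Miyaura coupling; a biaryl dialkylphosphine ligand is suited to biaryls with three ortho substituents and to free ortho-halophenols, and the flavone tolerates the mild phosphate base.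

Step 8
Reactants: 10 5,7-bis(benzyloxy)-2-{4-(benzyloxy)-3-[2,4-bis(benzyloxy)-6-hydroxyphenyl]phenyl}-4H-chromen-4-one; 11 methyl (2R,3S)-3-(4-methoxyphenyl)oxirane-2-carboxylate
Product: 12 methyl (2R,3R)-3-{3,5-bis(benzyloxy)-2-[2-(benzyloxy)-5-(5,7-bis(benzyloxy)-4-oxo-4H-chromen-2-yl)phenyl]phenoxy}-2-hydroxy-3-(4-methoxyphenyl)propanoate
Conditions: Cs2CO3 (0.3 equiv), 11 (1.3 equiv), DMF, 60 °C
Reagents that add atoms: none
Why: base-mediated SN2 opening of a 3-arylglycidate at its benzylic carbon by a phenoxide; backside attack inverts that carbon (S to R, the future flavanonol C2) while the ester-bearing carbon keeps its R configuration (future C3), and the basic aprotic medium suppresses the ion-pair pathway that would give retention.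

Step 9
Reactants: 12 methyl (2R,3R)-3-{3,5-bis(benzyloxy)-2-[2-(benzyloxy)-5-(5,7-bis(benzyloxy)-4-oxo-4H-chromen-2-yl)phenyl]phenoxy}-2-hydroxy-3-(4-methoxyphenyl)propanoate
Product: 13 (2R,3R)-3-{3,5-bis(benzyloxy)-2-[2-(benzyloxy)-5-(5,7-bis(benzyloxy)-4-oxo-4H-chromen-2-yl)phenyl]phenoxy}-2-hydroxy-3-(4-methoxyphenyl)propanoic acid
Conditions: LiOH, THF/H2O, 0 °C to rt; then 1 M HCl
Reagents that add atoms: lithium hydroxide (its oxygen), [Li+].[OH-]
Why: saponification of an alpha-hydroxy methyl ester, which is fast at low temperature; the alkoxide formed first makes the alpha proton less acidic, so epimerisation and elimination of the aryloxide should not compete.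

Step 10
Reactants: 13 (2R,3R)-3-{3,5-bis(benzyloxy)-2-[2-(benzyloxy)-5-(5,7-bis(benzyloxy)-4-oxo-4H-chromen-2-yl)phenyl]phenoxy}-2-hydroxy-3-(4-methoxyphenyl)propanoic acid
Product: 14 (2R,3R)-2-acetoxy-3-{3,5-bis(benzyloxy)-2-[2-(benzyloxy)-5-(5,7-bis(benzyloxy)-4-oxo-4H-chromen-2-yl)phenyl]phenoxy}-3-(4-methoxyphenyl)propanoic acid
Conditions: Ac2O, pyridine, CH2Cl2, 0 °C to rt; then H2O
Reagents that add atoms: acetic anhydride, CC(=O)OC(C)=O
Why: O-acetylation of a secondary alcohol; the mixed acetic anhydride formed at the carboxyl group is hydrolysed in the aqueous work-up, and the low temperature without an acyl-transfer catalyst guards the alpha centre.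

Step 11
Reactants: 14 (2R,3R)-2-acetoxy-3-{3,5-bis(benzyloxy)-2-[2-(benzyloxy)-5-(5,7-bis(benzyloxy)-4-oxo-4H-chromen-2-yl)phenyl]phenoxy}-3-(4-methoxyphenyl)propanoic acid
Product: 16 (2R,3R)-5,7-bis(benzyloxy)-8-[2-(benzyloxy)-5-(5,7-bis(benzyloxy)-4-oxo-4H-chromen-2-yl)phenyl]-2-(4-methoxyphenyl)-4-oxochroman-3-yl acetate, via mixed trifluoroacetic anhydride 15 (not isolated)
Conditions: TFAA (2 equiv), CH2Cl2 (dilute), 0 °C to rt
Reagents that add atoms: none
Why: Intramolecular Friedel–Crafts acylation, the known closure of 3-aryloxypropanoic acids to chroman-4-ones. TFAA converts the acid into mixed anhydride 15, whose alkyl acyl carbon (or the acylium ion in equilibrium with it) is attacked by C4a, with trifluoroacetate as leaving group and loss of a proton restoring the arene. Ring C closes in a 6-exo mode, the arene carbon attacking the carbonyl carbon through a six-membered transition state with the C=O bond outside the new ring. No stereocentre is formed, and C2 and C3 keep their configuration because neither C–O bond is broken. The acetoxy and acyl groups on C3 destabilise a cation at C2, so the 4-methoxybenzyl-type aryl ether should not ionise in trifluoroacetic acid at this temperature. Site selectivity on ring A comes from the tether, which reaches C4a (ortho to O1 and C5–OBn, para to C7–OBn) but not C6. The five-ring alternative onto the anisyl ring would have to attack meta to its methoxy group, and the flavone ring A is deactivated by its carbonyl. A small excess of TFAA and high dilution hold back intermolecular trifluoroacetylation and acylation at C6.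

Step 12
Reactants: 16 (2R,3R)-5,7-bis(benzyloxy)-8-[2-(benzyloxy)-5-(5,7-bis(benzyloxy)-4-oxo-4H-chromen-2-yl)phenyl]-2-(4-methoxyphenyl)-4-oxochroman-3-yl acetate
Product: 17 (2R,3R)-5,7-bis(benzyloxy)-8-[2-(benzyloxy)-5-(5,7-bis(benzyloxy)-4-oxo-4H-chromen-2-yl)phenyl]-3-hydroxy-2-(4-methoxyphenyl)chroman-4-one
Conditions: HCl (cat., anhydrous) in MeOH/CH2Cl2, rt to 35 °C
Reagents that add atoms: none
Why: acid-catalysed transesterification of a secondary acetate; base is avoided because the C3 enolate opens and epimerises ring C, while benzyl ethers, the flavone and the C2 ether are stable to dilute HCl in methanol.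

Step 13
Reactants: 17 (2R,3R)-5,7-bis(benzyloxy)-8-[2-(benzyloxy)-5-(5,7-bis(benzyloxy)-4-oxo-4H-chromen-2-yl)phenyl]-3-hydroxy-2-(4-methoxyphenyl)chroman-4-one
Product: 18 (2R,3R)-8-[5-(5,7-dihydroxy-4-oxo-4H-chromen-2-yl)-2-hydroxyphenyl]-3,5,7-trihydroxy-2-(4-hydroxyphenyl)chroman-4-one
Conditions: BBr3 (excess), pentamethylbenzene, CH2Cl2, −78 °C to rt; then MeOH, aqueous work-up
Reagents that add atoms: none
Why: Lewis-acid cleavage of aryl ethers; the five benzyl ethers should go at low temperature and the single anisole-type methyl ether on warming, pentamethylbenzene traps benzyl cations that would otherwise alkylate C6 of the phloroglucinol rings, and C2 and C3 are untouched because O1 is a vinylogous ester oxygen and a C2 cation is disfavoured by the oxygen and carbonyl at C3 and C4.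

## Compound list

1 | 2′,4′,6′-trihydroxyacetophenone | CC(=O)c1c(O)cc(O)cc1O | starting material
2 | 1-[2,4-bis(benzyloxy)-6-hydroxyphenyl]ethanone | CC(=O)c1c(O)cc(OCc2ccccc2)cc1OCc1ccccc1 | intermediate
3 | 4-hydroxy-3-iodobenzaldehyde | O=Cc1ccc(O)c(I)c1 | starting material
4 | 4-(benzyloxy)-3-iodobenzaldehyde | O=Cc1ccc(OCc2ccccc2)c(I)c1 | intermediate
5 | (E)-1-[2,4-bis(benzyloxy)-6-hydroxyphenyl]-3-[4-(benzyloxy)-3-iodophenyl]prop-2-en-1-one | O=C(/C=C/c1ccc(OCc2ccccc2)c(I)c1)c1c(O)cc(OCc2ccccc2)cc1OCc1ccccc1 | intermediate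
6 | 5,7-bis(benzyloxy)-2-[4-(benzyloxy)-3-iodophenyl]-4H-chromen-4-one | O=c1cc(-c2ccc(OCc3ccccc3)c(I)c2)oc2cc(OCc3ccccc3)cc(OCc3ccccc3)c12 | intermediate
7 | 5,7-bis(benzyloxy)-2-[4-(benzyloxy)-3-(4,4,5,5-tetramethyl-1,3,2-dioxaborolan-2-yl)phenyl]-4H-chromen-4-one | O=c1cc(-c2ccc(OCc3ccccc3)c(B3OC(C)(C)C(C)(C)O3)c2)oc2cc(OCc3ccccc3)cc(OCc3ccccc3)c12 | intermediate
8 | 3,5-bis(benzyloxy)phenol | Oc1cc(OCc2ccccc2)cc(OCc2ccccc2)c1 | starting material
9 | 3,5-bis(benzyloxy)-2-iodophenol | Oc1cc(OCc2ccccc2)cc(OCc2ccccc2)c1I | intermediate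
10 | 5,7-bis(benzyloxy)-2-{4-(benzyloxy)-3-[2,4-bis(benzyloxy)-6-hydroxyphenyl]phenyl}-4H-chromen-4-one | Oc1cc(OCc2ccccc2)cc(OCc2ccccc2)c1-c1cc(-c2cc(=O)c3c(OCc4ccccc4)cc(OCc4ccccc4)cc3o2)ccc1OCc1ccccc1 | intermediate
11 | methyl (2R,3S)-3-(4-methoxyphenyl)oxirane-2-carboxylate | COC(=O)[C@@H]1O[C@H]1c1ccc(OC)cc1 | starting material
12 | methyl (2R,3R)-3-{3,5-bis(benzyloxy)-2-[2-(benzyloxy)-5-(5,7-bis(benzyloxy)-4-oxo-4H-chromen-2-yl)phenyl]phenoxy}-2-hydroxy-3-(4-methoxyphenyl)propanoate | c1c(OCc6ccccc6)cc(OCc6ccccc6)c(-c3cc(-c4cc(=O)c5c(OCc6ccccc6)cc(OCc6ccccc6)cc5o4)ccc3OCc6ccccc6)c1O[C@H](c2ccc(OC)cc2)[C@H](C(=O)OC)O | intermediate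
13 | (2R,3R)-3-{3,5-bis(benzyloxy)-2-[2-(benzyloxy)-5-(5,7-bis(benzyloxy)-4-oxo-4H-chromen-2-yl)phenyl]phenoxy}-2-hydroxy-3-(4-methoxyphenyl)propanoic acid | c1c(OCc6ccccc6)cc(OCc6ccccc6)c(-c3cc(-c4cc(=O)c5c(OCc6ccccc6)cc(OCc6ccccc6)cc5o4)ccc3OCc6ccccc6)c1O[C@H](c2ccc(OC)cc2)[C@H](C(=O)O)O | intermediate
14 | (2R,3R)-2-acetoxy-3-{3,5-bis(benzyloxy)-2-[2-(benzyloxy)-5-(5,7-bis(benzyloxy)-4-oxo-4H-chromen-2-yl)phenyl]phenoxy}-3-(4-methoxyphenyl)propanoic acid | c1c(OCc6ccccc6)cc(OCc6ccccc6)c(-c3cc(-c4cc(=O)c5c(OCc6ccccc6)cc(OCc6ccccc6)cc5o4)ccc3OCc6ccccc6)c1O[C@H](c2ccc(OC)cc2)[C@H](C(=O)O)OC(C)=O | intermediate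
15 | mixed anhydride of acid 14 with trifluoroacetic acid | c1c(OCc6ccccc6)cc(OCc6ccccc6)c(-c3cc(-c4cc(=O)c5c(OCc6ccccc6)cc(OCc6ccccc6)cc5o4)ccc3OCc6ccccc6)c1O[C@H](c2ccc(OC)cc2)[C@H](C(=O)OC(=O)C(F)(F)F)OC(C)=O | intermediate
16 | (2R,3R)-5,7-bis(benzyloxy)-8-[2-(benzyloxy)-5-(5,7-bis(benzyloxy)-4-oxo-4H-chromen-2-yl)phenyl]-2-(4-methoxyphenyl)-4-oxochroman-3-yl acetate | O=C1c2c(OCc6ccccc6)cc(OCc6ccccc6)c(-c3cc(-c4cc(=O)c5c(OCc6ccccc6)cc(OCc6ccccc6)cc5o4)ccc3OCc6ccccc6)c2O[C@H](c2ccc(OC)cc2)[C@H]1OC(C)=O | intermediate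
17 | (2R,3R)-5,7-bis(benzyloxy)-8-[2-(benzyloxy)-5-(5,7-bis(benzyloxy)-4-oxo-4H-chromen-2-yl)phenyl]-3-hydroxy-2-(4-methoxyphenyl)chroman-4-one | O=C1c2c(OCc6ccccc6)cc(OCc6ccccc6)c(-c3cc(-c4cc(=O)c5c(OCc6ccccc6)cc(OCc6ccccc6)cc5o4)ccc3OCc6ccccc6)c2O[C@H](c2ccc(OC)cc2)[C@H]1O | intermediate
18 | (2R,3R)-8-[5-(5,7-dihydroxy-4-oxo-4H-chromen-2-yl)-2-hydroxyphenyl]-3,5,7-trihydroxy-2-(4-hydroxyphenyl)chroman-4-one | O=C1c2c(O)cc(O)c(-c3cc(-c4cc(=O)c5c(O)cc(O)cc5o4)ccc3O)c2O[C@H](c2ccc(O)cc2)[C@H]1O | target

## Step count and risks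

Total: 13 steps. Longest linear sequence: 11 steps (steps 1, 3, 4, 5, 7, 8, 9, 10, 11, 12, 13, from 1 to 18).

**Step 11 (key step).** If closure onto C4a is slow, the acid medium may ionise the C2–O bond (loss of the phenol or epimerisation at C2) or trifluoroacetylate a free C6 position. C4a is flanked by a benzyloxy group and sits on a ring that carries a bulky biaryl.
The fallback closes the ring before the biaryl is made. It sets out from 8 and 11 and returns at 16.
- Phenol 8 opens 11 under the conditions of step 8 to give methyl (2R,3R)-3-[3,5-bis(benzyloxy)phenoxy]-2-hydroxy-3-(4-methoxyphenyl)propanoate F1.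
- Saponification gives (2R,3R)-3-[3,5-bis(benzyloxy)phenoxy]-2-hydroxy-3-(4-methoxyphenyl)propanoic acid F2.
- Acetylation gives (2R,3R)-2-acetoxy-3-[3,5-bis(benzyloxy)phenoxy]-3-(4-methoxyphenyl)propanoic acid F3.
- Friedel–Crafts closure, onto a symmetric and unhindered ring where both ortho positions give the same product, gives (2R,3R)-5,7-bis(benzyloxy)-2-(4-methoxyphenyl)-4-oxochroman-3-yl acetate F4.
- NIS iodination at C8, the position between the ring oxygen and C7–OBn (C6 lies between two benzyloxy groups), gives (2R,3R)-5,7-bis(benzyloxy)-8-iodo-2-(4-methoxyphenyl)-4-oxochroman-3-yl acetate F5.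
- Suzuki coupling of F5 with boronate 7 under anhydrous conditions (Pd(OAc)2, SPhos, K3PO4, toluene) gives 16.

**Step 8.** Bimolecular substitution by the hindered ortho-aryl phenoxide may be slow. Opening through a benzylic ion pair with retention (leading to the cis series), attack at the ester, or decomposition of the glycidate could then take over.
The fallback changes the order of bond formation. It sets out from 9 and 11 and returns at 12. The small iodophenol 9, used in excess, opens 11 to give methyl (2R,3R)-3-[3,5-bis(benzyloxy)-2-iodophenoxy]-2-hydroxy-3-(4-methoxyphenyl)propanoate F6. Suzuki coupling of F6 with 7 then gives 12.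

**Step 13.** Ring C may open or epimerise at the 4-oxybenzylic C2–O1 bond, or C6 may be benzylated, during the time the strong Lewis acid needs to cleave the methyl ether.
The fallback removes the methyl ether from the plan. It sets out from 10 and returns at 18.
- Methyl (E)-3-[4-(benzyloxy)phenyl]prop-2-enoate F7 is epoxidised with a chiral dioxirane (a chiral ketone with Oxone, the enantiomer of the catalyst chosen accordingly) to methyl (2R,3S)-3-[4-(benzyloxy)phenyl]oxirane-2-carboxylate F8. Its enantiomeric purity would be raised by crystallisation.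
- F8 is carried with 10 through the conditions of steps 8 to 12. This gives in turn the hydroxy ester F9, the hydroxy acid F10, the acetoxy acid F11, the hexabenzyl flavanonol acetate F12 and the hexabenzyl flavanonol F13.
- Hydrogenolysis of F13 (H2, palladium on carbon, THF/MeOH, rt) gives 18 without any Lewis acid.

**Step 6.** Iodination may lack site selectivity, with attack between the two benzyloxy groups or double iodination.
The fallback is a directed ortho-metalation. It sets out from 8 and returns at 9. Phenol 8 is converted with MOMCl and i-Pr2NEt into 1,3-bis(benzyloxy)-5-(methoxymethoxy)benzene F14. Lithiation with n-BuLi in THF at 0 °C should occur next to the more strongly coordinating methoxymethoxy group, and quenching with I2 gives 1,5-bis(benzyloxy)-2-iodo-3-(methoxymethoxy)benzene F15. HCl in methanol then gives 9.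

## Further compounds

F1 | step 11 | methyl (2R,3R)-3-[3,5-bis(benzyloxy)phenoxy]-2-hydroxy-3-(4-methoxyphenyl)propanoate | c1c(OCc2ccccc2)cc(OCc2ccccc2)cc1O[C@H](c1ccc(OC)cc1)[C@H](C(=O)OC)O
F2 | step 11 | (2R,3R)-3-[3,5-bis(benzyloxy)phenoxy]-2-hydroxy-3-(4-methoxyphenyl)propanoic acid | c1c(OCc2ccccc2)cc(OCc2ccccc2)cc1O[C@H](c1ccc(OC)cc1)[C@H](C(=O)O)O
F3 | step 11 | (2R,3R)-2-acetoxy-3-[3,5-bis(benzyloxy)phenoxy]-3-(4-methoxyphenyl)propanoic acid | c1c(OCc2ccccc2)cc(OCc2ccccc2)cc1O[C@H](c1ccc(OC)cc1)[C@H](C(=O)O)OC(C)=O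
F4 | step 11 | (2R,3R)-5,7-bis(benzyloxy)-2-(4-methoxyphenyl)-4-oxochroman-3-yl acetate | O=C1c2c(OCc3ccccc3)cc(OCc3ccccc3)cc2O[C@H](c2ccc(OC)cc2)[C@H]1OC(C)=O
F5 | step 11 | (2R,3R)-5,7-bis(benzyloxy)-8-iodo-2-(4-methoxyphenyl)-4-oxochroman-3-yl acetate | O=C1c2c(OCc3ccccc3)cc(OCc3ccccc3)c(I)c2O[C@H](c2ccc(OC)cc2)[C@H]1OC(C)=O
F6 | step 8 | methyl (2R,3R)-3-[3,5-bis(benzyloxy)-2-iodophenoxy]-2-hydroxy-3-(4-methoxyphenyl)propanoate | c1c(OCc2ccccc2)cc(OCc2ccccc2)c(I)c1O[C@H](c1ccc(OC)cc1)[C@H](C(=O)OC)O
F7 | step 13 | methyl (E)-3-[4-(benzyloxy)phenyl]prop-2-enoate | COC(=O)/C=C/c1ccc(OCc2ccccc2)cc1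
F8 | step 13 | methyl (2R,3S)-3-[4-(benzyloxy)phenyl]oxirane-2-carboxylate | COC(=O)[C@@H]1O[C@H]1c1ccc(OCc2ccccc2)cc1
F9 | step 13 | methyl (2R,3R)-3-{3,5-bis(benzyloxy)-2-[2-(benzyloxy)-5-(5,7-bis(benzyloxy)-4-oxo-4H-chromen-2-yl)phenyl]phenoxy}-3-[4-(benzyloxy)phenyl]-2-hydroxypropanoate | c1c(OCc6ccccc6)cc(OCc6ccccc6)c(-c3cc(-c4cc(=O)c5c(OCc6ccccc6)cc(OCc6ccccc6)cc5o4)ccc3OCc6ccccc6)c1O[C@H](c2ccc(OCc6ccccc6)cc2)[C@H](C(=O)OC)O
F10 | step 13 | (2R,3R)-3-{3,5-bis(benzyloxy)-2-[2-(benzyloxy)-5-(5,7-bis(benzyloxy)-4-oxo-4H-chromen-2-yl)phenyl]phenoxy}-3-[4-(benzyloxy)phenyl]-2-hydroxypropanoic acid | c1c(OCc6ccccc6)cc(OCc6ccccc6)c(-c3cc(-c4cc(=O)c5c(OCc6ccccc6)cc(OCc6ccccc6)cc5o4)ccc3OCc6ccccc6)c1O[C@H](c2ccc(OCc6ccccc6)cc2)[C@H](C(=O)O)O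
F11 | step 13 | (2R,3R)-2-acetoxy-3-{3,5-bis(benzyloxy)-2-[2-(benzyloxy)-5-(5,7-bis(benzyloxy)-4-oxo-4H-chromen-2-yl)phenyl]phenoxy}-3-[4-(benzyloxy)phenyl]propanoic acid | c1c(OCc6ccccc6)cc(OCc6ccccc6)c(-c3cc(-c4cc(=O)c5c(OCc6ccccc6)cc(OCc6ccccc6)cc5o4)ccc3OCc6ccccc6)c1O[C@H](c2ccc(OCc6ccccc6)cc2)[C@H](C(=O)O)OC(C)=O
F12 | step 13 | (2R,3R)-5,7-bis(benzyloxy)-8-[2-(benzyloxy)-5-(5,7-bis(benzyloxy)-4-oxo-4H-chromen-2-yl)phenyl]-2-[4-(benzyloxy)phenyl]-4-oxochroman-3-yl acetate | O=C1c2c(OCc6ccccc6)cc(OCc6ccccc6)c(-c3cc(-c4cc(=O)c5c(OCc6ccccc6)cc(OCc6ccccc6)cc5o4)ccc3OCc6ccccc6)c2O[C@H](c2ccc(OCc6ccccc6)cc2)[C@H]1OC(C)=O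
F13 | step 13 | (2R,3R)-5,7-bis(benzyloxy)-8-[2-(benzyloxy)-5-(5,7-bis(benzyloxy)-4-oxo-4H-chromen-2-yl)phenyl]-2-[4-(benzyloxy)phenyl]-3-hydroxychroman-4-one | O=C1c2c(OCc6ccccc6)cc(OCc6ccccc6)c(-c3cc(-c4cc(=O)c5c(OCc6ccccc6)cc(OCc6ccccc6)cc5o4)ccc3OCc6ccccc6)c2O[C@H](c2ccc(OCc6ccccc6)cc2)[C@H]1O
F14 | step 6 | 1,3-bis(benzyloxy)-5-(methoxymethoxy)benzene | COCOc1cc(OCc2ccccc2)cc(OCc2ccccc2)c1
F15 | step 6 | 1,5-bis(benzyloxy)-2-iodo-3-(methoxymethoxy)benzene | COCOc1cc(OCc2ccccc2)cc(OCc2ccccc2)c1I
A1 | alternative 1 | biaryl precursor with a 2,4,6-tris(methoxymethoxy)phenyl ynone and a methoxymethyl-protected chalcone epoxide | COCOc1cc(OCOC)c(C(=O)C#Cc2ccc(OCOC)c(c2)-c2c(OCOC)c(C(=O)[C@@H]3O[C@H]3c3ccc(OCOC)cc3)c(OCc3ccccc3)cc2OCc2ccccc2)c(OCOC)c1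
A2 | alternative 1 | target as its flavanonol 5,7-dibenzyl ether | O=C1c2c(OCc6ccccc6)cc(OCc6ccccc6)c(-c3cc(-c4cc(=O)c5c(O)cc(O)cc5o4)ccc3O)c2O[C@H](c2ccc(O)cc2)[C@H]1O
A3 | alternative 2 | {[2-(benzyloxy)-5-(1,3-dioxolan-2-yl)phenyl]ethynyloxy}triisopropylsilane | CC(C)[Si](OC#Cc1cc(C2OCCO2)ccc1OCc1ccccc1)(C(C)C)C(C)C
A4 | alternative 2 | 3-ethoxycyclobut-2-en-1-one | CCOC1=CC(=O)C1
A5 | alternative 2 | 2-[2-(benzyloxy)-5-(1,3-dioxolan-2-yl)phenyl]-5-ethoxy-3-(triisopropylsilyloxy)phenol | CCOc1cc(O)c(-c2cc(C3OCCO3)ccc2OCc2ccccc2)c(O[Si](C(C)C)(C(C)C)C(C)C)c1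
A6 | alternative 3 | (2R,3R)-5,7-bis(benzyloxy)-8-[2-(benzyloxy)-5-ethynylphenyl]-2-[4-(benzyloxy)phenyl]-3-(tert-butyldimethylsilyloxy)chroman-4-one | O=C1c2c(OCc6ccccc6)cc(OCc6ccccc6)c(-c3cc(C#C)ccc3OCc6ccccc6)c2O[C@H](c2ccc(OCc6ccccc6)cc2)[C@H]1O[Si](C)(C)C(C)(C)C
A7 | alternative 3 | fully protected target with 3-O-tert-butyldimethylsilyl and six benzyl ethers | O=C1c2c(OCc6ccccc6)cc(OCc6ccccc6)c(-c3cc(-c4cc(=O)c5c(OCc6ccccc6)cc(OCc6ccccc6)cc5o4)ccc3OCc6ccccc6)c2O[C@H](c2ccc(OCc6ccccc6)cc2)[C@H]1O[Si](C)(C)C(C)(C)C
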